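**The decision.** Choose to reckon these flasks by one ratio instead of the clock, and start from what stands here:

| setting | teal | amber | south | east |
|---|---|---|---|---|
| starting complex | 0.74 M | 2.3 M | 2.0 M | 0.60 M |
| incoming ligand | 2.2 M | 2.2 M | 2.20 M | 2.20 M |
| temperature | 95 °C | 106 °C | 100 °C | 100 °C |
| remark | run made earlier | run made earlier |  |  |
| time |  |  | 8.0 h | 8.0 h |

- teal (time / h: complex with one exchanged / %, starting complex / %): 0.667: 34.7, 61.1; 1.33: 47.9, 42.0; 2.00: 52.5, 31.5; 2.50: 52.4, 26.0; 3.00: 53.9, 23.2; 4.00: 53.8, 17.8
- amber (time / h: complex with one exchanged / %, starting complex / %): 0.333: 31.7, 65.5; 0.500: 36.0, 57.9; 0.833: 42.2, 49.6; 1.33: 45.3, 45.1; 2.50: 46.7, 41.1; 4.00: 46.5, 41.5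

(standard deviation of a reading: 0.5 percentage points)

1. the winner by amount of complex with one exchanged, in percent of the starting complex charged; "neither" if no more than 2 percentage points parts them (south / east / neither)
2. how much complex with one exchanged is there at the end, in percent of the starting complex charged: south
3. how much complex with one exchanged is there at the end, in percent of the starting complex charged: east



**The fork.** Follow one molecule of starting complex. An incoming ligand turns it into complex with one exchanged at a rate k1[starting complex][incoming ligand], and a second ligand carries it on at k2[complex with one exchanged][incoming ligand]. Assume this scheme, so that [incoming ligand] stands in both rates and cancels from their ratio. Then the amount y of complex with one exchanged follows the remaining fraction x of starting complex along y = (x^s − x)/(1 − s), whatever the ligand does, where s is the fork ratio k2/k1, the selectivity factor.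

**Reading it.** At the peak of y, making equals using up, so there [starting complex]/[complex with one exchanged] equals s. Teal's complex with one exchanged reads 53.9% and then 53.8%, level within the scatter of 0.5 percentage points, so take the reading at 3.00 h as near the peak: it gives s = 0.430, a value read off scattered readings. The curve then peaks at 52.9%, with 22.8% of starting complex left. Amber, a different flask at 106 °C, stalled at 41.1% of starting complex, where the curve gives 47.6% against its reading of 46.7%, so carry s to 100 °C.

**My reckoning.** South has more ligand per complex than amber, so expect it to stop below amber's remainder, between 47.6% and 52.9%. East has more ligand per complex than teal and should pass the peak; at the forecast's remainder of 8%, the curve gives 45.2%. My lower figure for south stands above that by more than the margin.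

**The forecast.** It named south, with 48% for south and 44% for east: “South wins narrowly.”

**The flasks.** The answer is south, which holds more, with 50.5% for south against 45.4% for east.

    starting complex + incoming ligand → leaving ligand + complex with one exchanged (k = 0.550 M⁻¹ h⁻¹, Ea = 84.0 kJ mol⁻¹)
    complex with one exchanged + incoming ligand → leaving ligand + complex with two exchanged (k = 0.240 M⁻¹ h⁻¹, Ea = 101 kJ mol⁻¹)
    incoming ligand → decomposed reagent (k = 0.290 h⁻¹, Ea = 114 kJ mol⁻¹)
    (constants at 100 °C)

South's steps ran while incoming ligand lasted: it stood at 1.80% of its charge at 4.00 h, with starting complex at 34.8% then and 34.0% at 8.00 h. East still held 15.9% of its ligand at 4.00 h, and its starting complex went on from 12.5% to 8.48%, past the peak, while complex with one exchanged came down from 49.4%. The curve at south's remainder gives 50.7%. At the 7.1% left in a flask like south with 0.50 M of starting complex it gives 43.8%, and that flask held 43.3%.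

(Readings and results come from a simulation for an exercise, and the scatter is random.)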